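## Structural features

The target is an achiral depside: two benzene rings joined only through an aryl ester, with no other ring and no stereocenter, so no stereochemical relationship has to be set. Ring A is the acyl half, a 2-hydroxy-4-methoxy-6-(2-oxoheptyl)benzoyl unit whose carbonyl carbon on C1 is wedged between the C2 oxygen and the C6 side chain. Ring B is the phenolic half, a 2'-methoxy-6'-(2-oxoheptyl)benzoic acid that carries the ester oxygen on C4', a carbon flanked by the two ring CH groups C3' and C5'. The fragile elements are three. The aryl salicylate ester is cleaved by hydroxide, alkoxides and amines. The two benzyl alkyl ketones sit ortho to a carboxyl function and can close to isocoumarins under dehydrating acid or to naphthalenediols under base. The free ring B acid is itself attached to a doubly ortho-substituted carbon. The real difficulty is therefore to make an ester at a carbonyl with two ortho neighbours, to keep the two carboxyl groups distinct, and to free the ring B acid at the end without base. The key step exploits two facts: the carboxylate oxygen of ring A lies outside the C2/C6 pocket and can serve as the nucleophile, and C4'–H is the only C–H of ring B with no ortho substituent, so boron can be placed there by steric control and ring B never has to be a phenol.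

## Logic of the disconnections

18 to 17: the bonds restored as masks are the four C–O bonds of two dioxolanes, the O–CH2 bond of a methoxymethyl acetal on the C2 oxygen of ring A, and the O–C(CH3)3 bond of the ring B ester. All four fall in one acidic operation that needs no nucleophile, which is what the depside ester tolerates. The gain is that ketones, phenol and acid are silent during assembly. The demand is that the final acid removes everything without dehydrating the keto acid.

17 to 8 and 16: the O–C4' bond between the ring A carboxylate oxygen and ring B is cut. Cutting here, and not at the acyl carbon, means the forward step never has to push a weak phenol into the hindered carbonyl of ring A. The molecule splits into two monocyclic halves of equal size. The demand is an oxidative copper coupling in which the carboxylate of 8 is the only oxygen nucleophile and in which acid-labile masks survive a Lewis-acidic copper salt.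

16 to 15, then to 13 and 14: first the two B–O bonds to pinacol, then the C4'–B bond, are cut back to a C–H bond. The reason is that C4'–H is the only unflanked ring hydrogen of 13, so no directing group or phenol is needed. The demand is sterically governed iridium catalysis that leaves ketal and tert-butyl ester alone, followed by a neutral release of the boronic acid.

13 to 12, then to 10 and 4 by way of 11: the two ketal C–O bonds and then the benzylic C–C(=O) bond are cut. The side chain thus comes from a simple ortho-toluate and an acyl donor in one C–C bond formation. The demand is a clean lateral deprotonation and an acylation that stops at the ketone, then a ketalization mild enough for a tert-butyl ester.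

10 to 9: the O–C(CH3)3 bond is cut. The tert-butyl ester is chosen because it survives a lithium amide and leaves later by alkyl–oxygen cleavage. The demand is an esterification by O-alkylation, since the acyl carbon of 9 is hindered.

8 to 7: the acid is traced to its ethyl ester (O–ethyl bond). The ester is what makes the lateral chemistry possible and is already present in the starting material. The demand is a forcing saponification that the base-stable masks of 7 must outlast.

7 to 6, then to 3 and 4 by way of 5: again the ketal C–O bonds and the benzylic C–C(=O) bond are cut, the same construction as for ring B, with the same acyl donor serving both halves. The demand is a ketalization that does not remove the methoxymethyl group.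

3 to 2 to 1: the O–CH2 bond of the methoxymethyl ether and the O–CH3 bond at C4 are cut. This leads to a commercial resorcylate in which the two phenols differ inherently, one being chelated to the ester. The demand is a mono-methylation at the free C4 hydroxyl only.

## Other disconnections considered

Alternative 1: The cut runs through ring A itself. Its C1–C2 and C5–C6 bonds are broken, so that the depside ester already exists in the aryl alkynoate A1 and the remaining four ring carbons come from the silyl ketene acetal diene A2. The forward step is a Diels–Alder addition of A2 across the triple bond of A1; the adduct would aromatize by eliminating one methoxy group and the silyl group to give the salicylate A3.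
- In its favour: the 2-hydroxy/4-methoxy pattern is written into the diene, so ring A needs no phenol protection and no selective methylation. The ester is made by acylating a phenol with an unhindered alkynoic acid. On both points this plan is better than the chosen one. On regiochemistry it is its equal, because the polarized ynoate and the diene can combine in only one sense.
- Against it: ring B must be made as a free phenol and as a benzyl ester, which costs an oxidation and an ester exchange beyond the chosen sequence. The propargylic CH2 of A1, lying between alkyne and ketal, can isomerize to an allenoate. The aryl ester of A1 is an activated acyl donor that the nucleophilic diene could attack at the carbonyl or add to in a conjugate sense without ring closure. A beta-alkylated ynoate is also a slow dienophile.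
- Comparison: mechanistically a pericyclic ring synthesis stands against a copper redox coupling. Structurally it saves one protecting group. In step count it is longer, with a two-operation endgame (hydrogenolysis and ketal hydrolysis) against one.

Alternative 2: Two bonds are cut, the depside C(acyl)–O bond and the C1–C6 bond of ring A, leading to the diketo-dioxinone A4 and the ring B phenol A5. In the forward step, heating A4 with A5 would unmask a ketene that acylates the phenol oxygen; an amine base would then close ring A by aldol condensation, dehydration and enolization to give the resorcylate A6.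
- In its favour: the ester forms at a ketene carbon that has no ortho neighbours yet, under neutral conditions, so the steric problem is avoided as fully as in the chosen plan (equal on this point). Two skeletal bonds and a ring arise in one operation, which is better bond economy than a single C–O coupling.
- Against it: A6 carries two free phenols, so a selective 4-O-methylation must follow on a molecule that already holds the base-sensitive depside. The chosen plan settles this in step 1 on a simple ester. A4 is a polycarbonyl chain that needs several Claisen-type steps and is prone to premature cyclization. The amine used for aromatization can attack the aryl ester. Ring B again has to be a phenol and a benzyl ester.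
- Comparison: the cascade is more elegant, but the route is longer overall, and the late methylation is a selectivity burden that the chosen route does not have.

Alternative 3: The cut removes the carbonyl carbon: both the C1–C(=O) and the C(=O)–O bonds are broken, giving the ring A iodide A7, the ring B phenol A8 and carbon monoxide A9. In the forward step a zerovalent palladium catalyst with a wide-bite-angle bisphosphine and an amine base would add into the C–I bond, insert A9, and pass the acyl group to A8 to give A10.
- In its favour: like the chosen step it avoids attack of a weak nucleophile on a pre-formed hindered acid derivative (equal). It needs no carboxyl group on ring A, so the forcing ester hydrolysis of the chosen route disappears (better). The arene that precedes A7 is symmetric, so its iodination has one sensible site.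
- Against it: that symmetry forces two identical benzyl ethers. After the coupling both must be removed and the C4 hydroxyl methylated selectively on the finished depside. Oxidative addition and insertion at an electron-rich, doubly ortho-substituted iodide are expected to be slow, and phenols are weak partners for acylpalladium species. A toxic gas is handled, and ring B must first be oxidized to a phenol.
- Comparison: both plans use a transition metal to escape the tetrahedral intermediate. The chosen plan reaches the target in one operation after coupling; this one needs three (hydrogenolysis, methylation, acid).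

Key step: step 11

Remarks on the chemistry:
- The target has no stereocenter.
- Structures 8, 16 and 17 were checked atom by atom against the target and need no correction.
- The iridium borylation delivers a pinacol boronate (15), so a separate neutral cleavage to the boronic acid 16 is included (step 10).
- Both ketalizations are run under aprotic silyl triflate catalysis to spare the methoxymethyl ether and the tert-butyl ester.
- Cu(OTf)2 is taken as substoichiometric with air as terminal oxidant, and commercial LiN(iPr)2 solution is assumed.

## Route

Step 1
Reactants: 1 ethyl 2,4-dihydroxy-6-methylbenzoate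
Product: 2 ethyl 2-hydroxy-4-methoxy-6-methylbenzoate
Conditions: MeI (1.05 equiv), K2CO3 (1.1 equiv), acetone, rt
Reagents that add atoms: iodomethane, CI
Why: Williamson etherification; the C4 hydroxyl is the more acidic, unchelated phenol, whereas the C2 hydroxyl is held in a hydrogen bond to the ester carbonyl, so one equivalent of MeI should methylate C4–OH selectively.

Step 2
Reactants: 2 ethyl 2-hydroxy-4-methoxy-6-methylbenzoate
Product: 3 ethyl 4-methoxy-2-(methoxymethoxy)-6-methylbenzoate
Conditions: NaH, THF, 0 °C; then MOMCl, 0 °C → rt
Reagents that add atoms: chloromethyl methyl ether, COCCl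
Why: O-alkylation of the chelated phenol after full deprotonation; the methoxymethyl acetal is stable to the bases of steps 3 and 5 and to the copper coupling, and is removed in the final acid treatment.

Step 3
Reactants: 3 ethyl 4-methoxy-2-(methoxymethoxy)-6-methylbenzoate; 4 N-methoxy-N-methylhexanamide
Product: 6 ethyl 4-methoxy-2-(methoxymethoxy)-6-(2-oxoheptyl)benzoate, via benzylic organolithium 5 (not isolated)
Conditions: LiN(iPr)2 (1.2 equiv), THF, −78 °C; then 4, −78 → −40 °C; aq. NH4Cl
Reagents that add atoms: none
Why: Lateral lithiation of an ortho-toluate (the ester acidifies the C6 methyl group) followed by Weinreb acylation; the chelated tetrahedral adduct holds until the quench, so the ketone cannot be attacked or deprotonated in the flask, and the doubly ortho-substituted ester resists self-condensation.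

Step 4
Reactants: 6 ethyl 4-methoxy-2-(methoxymethoxy)-6-(2-oxoheptyl)benzoate
Product: 7 ethyl 4-methoxy-2-(methoxymethoxy)-6-[(2-pentyl-1,3-dioxolan-2-yl)methyl]benzoate
Conditions: (TMSOCH2)2 (2.5 equiv), TMSOTf (5 mol %), CH2Cl2, −78 → −20 °C; pyridine quench
Reagents that add atoms: 1,2-bis(trimethylsilyloxy)ethane, C[Si](C)(C)OCCO[Si](C)(C)C
Why: Noyori ketalization; catalytic silyl triflate and the bis-silyl glycol close the dioxolane at low temperature without protic acid or heat, which should spare the methoxymethyl ether and avoid cyclization of the keto ester to an isocoumarin. The ketal is needed because hot base in step 5 would otherwise condense the ketone onto the ortho ester.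

Step 5
Reactants: 7 ethyl 4-methoxy-2-(methoxymethoxy)-6-[(2-pentyl-1,3-dioxolan-2-yl)methyl]benzoate
Product: 8 4-methoxy-2-(methoxymethoxy)-6-[(2-pentyl-1,3-dioxolan-2-yl)methyl]benzoic acid
Conditions: KOH (10 equiv), DMSO/H2O (4:1), 90 °C; then 0 °C, EtOAc overlay, 1 M HCl to pH 4
Reagents that add atoms: potassium hydroxide, [K+].[OH-]
Why: Saponification of a doubly ortho-substituted benzoate needs hot hydroxide in a dipolar solvent; ketal, acetal and aryl methyl ether are inert to base, and a cold, pH-controlled acidification should free the acid without hydrolysing them. The acid is used promptly in step 11.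

Step 6
Reactants: 9 2-methoxy-6-methylbenzoic acid
Product: 10 tert-butyl 2-methoxy-6-methylbenzoate
Conditions: Cl3CC(=NH)OtBu (2 equiv), BF3·OEt2 (5 mol %), CH2Cl2/cyclohexane, rt
Reagents that add atoms: tert-butyl 2,2,2-trichloroacetimidate, CC(C)(C)OC(=N)C(Cl)(Cl)Cl
Why: Acid-catalysed O-alkylation of the carboxylic acid by the imidate goes through a tert-butyl cation at oxygen, so the two ortho groups that shield the carbonyl carbon do not interfere. The tert-butyl ester survives the lithium amide and later leaves by alkyl–oxygen cleavage, with no nucleophile that could attack the depside.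

Step 7
Reactants: 10 tert-butyl 2-methoxy-6-methylbenzoate; 4 N-methoxy-N-methylhexanamide
Product: 12 tert-butyl 2-methoxy-6-(2-oxoheptyl)benzoate, via benzylic organolithium 11 (not isolated)
Conditions: LiN(iPr)2 (1.2 equiv), THF, −78 °C; then 4, −78 → −40 °C; aq. NH4Cl
Reagents that add atoms: none
Why: The same lateral lithiation and Weinreb acylation as in step 3; the bulky tert-butyl ester suppresses self-condensation of anion 11, and the methoxy group is not a competitive site for the amide base at −78 °C.

Step 8
Reactants: 12 tert-butyl 2-methoxy-6-(2-oxoheptyl)benzoate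
Product: 13 tert-butyl 2-methoxy-6-[(2-pentyl-1,3-dioxolan-2-yl)methyl]benzoate
Conditions: (TMSOCH2)2 (2.5 equiv), TMSOTf (5 mol %), CH2Cl2, −78 → −20 °C; pyridine quench
Reagents that add atoms: 1,2-bis(trimethylsilyloxy)ethane, C[Si](C)(C)OCCO[Si](C)(C)C
Why: Noyori ketalization as in step 4; with only catalytic silyl triflate below −20 °C the tert-butyl ester should remain intact, and the ketal shields the ketone from the boron hydride by-product of step 9 and from lactonization later.

Step 9
Reactants: 13 tert-butyl 2-methoxy-6-[(2-pentyl-1,3-dioxolan-2-yl)methyl]benzoate; 14 bis(pinacolato)diboron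
Product: 15 tert-butyl 2-methoxy-6-[(2-pentyl-1,3-dioxolan-2-yl)methyl]-4-(4,4,5,5-tetramethyl-1,3,2-dioxaborolan-2-yl)benzoate
Conditions: [Ir(OMe)(cod)]2 (1.5 mol %), 4,4'-di-tert-butyl-2,2'-bipyridine (3 mol %), 14 (1.0 equiv), THF, 60 °C, N2
Reagents that add atoms: none
Why: Iridium-catalysed aromatic C–H borylation is governed by sterics: C3–H is ortho to the methoxy group and C5–H ortho to the side chain, so the bulky tris(boryl)iridium species should select C4–H, the only ring hydrogen without an ortho neighbour. Ester, ketal and ether are tolerated.

Step 10
Reactants: 15 tert-butyl 2-methoxy-6-[(2-pentyl-1,3-dioxolan-2-yl)methyl]-4-(4,4,5,5-tetramethyl-1,3,2-dioxaborolan-2-yl)benzoate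
Product: 16 {4-(tert-butoxycarbonyl)-3-methoxy-5-[(2-pentyl-1,3-dioxolan-2-yl)methyl]phenyl}boronic acid
Conditions: NaIO4 (3 equiv), NH4OAc (3 equiv), acetone/H2O (1:1), rt
Reagents that add atoms: water, O
Why: Oxidative cleavage of the pinacol ester: the boronate equilibrates with boronic acid and pinacol in aqueous acetone and periodate destroys the diol irreversibly. The ammonium acetate buffer keeps the medium near neutral, so ketal and tert-butyl ester should survive.

Step 11
Reactants: 8 4-methoxy-2-(methoxymethoxy)-6-[(2-pentyl-1,3-dioxolan-2-yl)methyl]benzoic acid (1.0 equiv); 16 {4-(tert-butoxycarbonyl)-3-methoxy-5-[(2-pentyl-1,3-dioxolan-2-yl)methyl]phenyl}boronic acid (1.5 equiv)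
Product: 17 tert-butyl 2-methoxy-4-({4-methoxy-2-(methoxymethoxy)-6-[(2-pentyl-1,3-dioxolan-2-yl)methyl]benzoyl}oxy)-6-[(2-pentyl-1,3-dioxolan-2-yl)methyl]benzoate
Conditions: Cu(OTf)2 (0.4 equiv), urea (2 equiv), powdered 4 Å molecular sieves, EtOAc, 60 °C, dry air
Reagents that add atoms: none
Why: Chan–Lam-type oxidative esterification: acid 8 exchanges onto Cu(OTf)2 to give a divalent copper carboxylate (urea takes up the triflic acid), the aryl group of 16 passes from boron to copper, and oxidation by a second divalent copper centre or by air gives a trivalent copper aryl carboxylate. C–O reductive elimination then forms the O–C4' bond and releases monovalent copper, which air returns to the divalent state. The closest known reaction type is the copper-mediated coupling of carboxylic acids with arylboronic acids under Cu(OTf)2 and urea, an extension of the Chan–Lam O-arylation of phenols. No ring is closed and no stereocenter is formed. Site selectivity is not in question at this stage, because the new bond can form only at the carbon that carried boron, C4', fixed in step 9. Chemoselectivity rests on 8 having a single oxygen nucleophile: the C2 hydroxyl is a methoxymethyl ether, and triflate, unlike acetate, cannot be arylated. The bond is made at the carboxylate oxygen, outside the C2/C6 pocket, so the ortho groups never have to admit a nucleophile at the carbonyl carbon. Sieves and urea keep water and free triflic acid low so that ketals, acetal and tert-butyl ester should survive, and the excess of 16 covers protodeboronation and homocoupling.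

Step 12
Reactants: 17 tert-butyl 2-methoxy-4-({4-methoxy-2-(methoxymethoxy)-6-[(2-pentyl-1,3-dioxolan-2-yl)methyl]benzoyl}oxy)-6-[(2-pentyl-1,3-dioxolan-2-yl)methyl]benzoate
Product: 18 4-{[2-hydroxy-4-methoxy-6-(2-oxoheptyl)benzoyl]oxy}-2-methoxy-6-(2-oxoheptyl)benzoic acid
Conditions: TFA/CH2Cl2/H2O (10:10:1), 0 °C → rt; toluene co-evaporation below 30 °C
Reagents that add atoms: water, O
Why: Acid-mediated global deprotection: aqueous trifluoroacetic acid hydrolyses both dioxolanes and the methoxymethyl acetal and cleaves the tert-butyl ester by alkyl–oxygen fission, none of which needs a nucleophile at the depside carbonyl. Water and low temperature disfavour dehydrative closure of the liberated keto acid to an isocoumarin.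

## Compound list

1 | ethyl 2,4-dihydroxy-6-methylbenzoate | CCOC(=O)c1c(C)cc(O)cc1O | starting material
2 | ethyl 2-hydroxy-4-methoxy-6-methylbenzoate | CCOC(=O)c1c(C)cc(OC)cc1O | intermediate
3 | ethyl 4-methoxy-2-(methoxymethoxy)-6-methylbenzoate | CCOC(=O)c1c(C)cc(OC)cc1OCOC | intermediate
4 | N-methoxy-N-methylhexanamide | CCCCCC(=O)N(C)OC | starting material
5 | [2-(ethoxycarbonyl)-5-methoxy-3-(methoxymethoxy)benzyl]lithium | CCOC(=O)c1c(C[Li])cc(OC)cc1OCOC | intermediate
6 | ethyl 4-methoxy-2-(methoxymethoxy)-6-(2-oxoheptyl)benzoate | CCCCCC(=O)Cc1cc(OC)cc(OCOC)c1C(=O)OCC | intermediate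
7 | ethyl 4-methoxy-2-(methoxymethoxy)-6-[(2-pentyl-1,3-dioxolan-2-yl)methyl]benzoate | CCCCCC1(Cc2cc(OC)cc(OCOC)c2C(=O)OCC)OCCO1 | intermediate
8 | 4-methoxy-2-(methoxymethoxy)-6-[(2-pentyl-1,3-dioxolan-2-yl)methyl]benzoic acid | CCCCCC1(Cc2cc(OC)cc(OCOC)c2C(=O)O)OCCO1 | intermediate
9 | 2-methoxy-6-methylbenzoic acid | COc1cccc(C)c1C(=O)O | starting material
10 | tert-butyl 2-methoxy-6-methylbenzoate | COc1cccc(C)c1C(=O)OC(C)(C)C | intermediate
11 | [2-(tert-butoxycarbonyl)-3-methoxybenzyl]lithium | [Li]Cc1cccc(OC)c1C(=O)OC(C)(C)C | intermediate
12 | tert-butyl 2-methoxy-6-(2-oxoheptyl)benzoate | CCCCCC(=O)Cc1cccc(OC)c1C(=O)OC(C)(C)C | intermediate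
13 | tert-butyl 2-methoxy-6-[(2-pentyl-1,3-dioxolan-2-yl)methyl]benzoate | CCCCCC1(Cc2cccc(OC)c2C(=O)OC(C)(C)C)OCCO1 | intermediate
14 | bis(pinacolato)diboron | CC1(C)OB(OC1(C)C)B1OC(C)(C)C(C)(C)O1 | starting material
15 | tert-butyl 2-methoxy-6-[(2-pentyl-1,3-dioxolan-2-yl)methyl]-4-(4,4,5,5-tetramethyl-1,3,2-dioxaborolan-2-yl)benzoate | CCCCCC1(Cc2cc(B3OC(C)(C)C(C)(C)O3)cc(OC)c2C(=O)OC(C)(C)C)OCCO1 | intermediate
16 | {4-(tert-butoxycarbonyl)-3-methoxy-5-[(2-pentyl-1,3-dioxolan-2-yl)methyl]phenyl}boronic acid | CCCCCC1(Cc2cc(B(O)O)cc(OC)c2C(=O)OC(C)(C)C)OCCO1 | intermediate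
17 | tert-butyl 2-methoxy-4-({4-methoxy-2-(methoxymethoxy)-6-[(2-pentyl-1,3-dioxolan-2-yl)methyl]benzoyl}oxy)-6-[(2-pentyl-1,3-dioxolan-2-yl)methyl]benzoate | CCCCCC1(Cc2cc(OC)cc(OCOC)c2C(=O)Oc2cc(CC3(CCCCC)OCCO3)c(C(=O)OC(C)(C)C)c(OC)c2)OCCO1 | intermediate
18 | 4-{[2-hydroxy-4-methoxy-6-(2-oxoheptyl)benzoyl]oxy}-2-methoxy-6-(2-oxoheptyl)benzoic acid | CCCCCC(=O)Cc1cc(OC)cc(O)c1C(=O)Oc1cc(CC(=O)CCCCC)c(C(=O)O)c(OC)c1 | target

## Step count and least certain steps

Total step count: 12. Longest linear sequence: 7 steps (steps 1–5, 11, 12, or equally steps 6–10, 11, 12).

Step 11 (key step).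
- What may go wrong: slow aryl transfer and reductive elimination at the bulky, chelating carboxylate would let protodeboronation, homocoupling or oxidation of the boronic acid to a phenol take over. Triflic acid released from the copper salt could also strip a ketal, the acetal or the tert-butyl group during the coupling, creating new nucleophiles.
- Fallback (sets out from 16 and 8, returns at 17): the boronic acid 16 would be oxidized (H2O2, NaHCO3, THF/H2O, 0 °C) to the phenol tert-butyl 4-hydroxy-2-methoxy-6-[(2-pentyl-1,3-dioxolan-2-yl)methyl]benzoate F1. Acid 8 would be converted with cyanuric fluoride and pyridine (CH2Cl2, −10 °C) into 4-methoxy-2-(methoxymethoxy)-6-[(2-pentyl-1,3-dioxolan-2-yl)methyl]benzoyl fluoride F2, a small acyl donor suited to hindered carbonyls. The sodium phenoxide of F1 (NaH, THF) would then be acylated by F2 (0 → 40 °C) to give 17 under base only, which all masks tolerate.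

Step 12.
- What may go wrong: dehydrative lactonization of the freed keto acid on ring B, attack of the ring A enol on the depside carbonyl with expulsion of ring B, and Friedel–Crafts alkylation of the electron-rich ring A by tert-butyl or methoxymethyl cations.
- Fallback (sets out from 17, returns at 18): the unmasking would be split into two stages. Dilute aqueous HCl in THF (rt to 40 °C) would hydrolyse the ketals and the acetal while the carboxyl group is still an ester and cannot lactonize, giving tert-butyl 4-{[2-hydroxy-4-methoxy-6-(2-oxoheptyl)benzoyl]oxy}-2-methoxy-6-(2-oxoheptyl)benzoate F3. The tert-butyl group would then be removed by Lewis-acid fragmentation with ZnBr2 in dry CH2Cl2 at rt, without a strong protic acid, to give 18.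

Step 4.
- What may go wrong: silyl-triflate-mediated acetal exchange could remove the methoxymethyl group in competition with ketalization.
- Fallback (sets out from 2, returns at 7): the phenol would be carried as a benzyl ether, which is inert to silyl triflate. Benzylation of 2 (BnBr, K2CO3, DMF) would give ethyl 2-(benzyloxy)-4-methoxy-6-methylbenzoate F4. Lateral lithiation and acylation with 4 as in step 3 would give ethyl 2-(benzyloxy)-4-methoxy-6-(2-oxoheptyl)benzoate F5. Noyori ketalization would give ethyl 2-(benzyloxy)-4-methoxy-6-[(2-pentyl-1,3-dioxolan-2-yl)methyl]benzoate F6. Hydrogenolysis (H2, palladium on carbon (Pd/C), EtOAc, trace Et3N) would give ethyl 2-hydroxy-4-methoxy-6-[(2-pentyl-1,3-dioxolan-2-yl)methyl]benzoate F7. Methoxymethylation (NaH, MOMCl, THF) would then give 7.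

Step 8.
- What may go wrong: the ester carbonyl could participate with the activated ketone and the tert-butyl group ionize, leading to lactonization with loss of isobutene.
- Fallback (sets out from 9, returns at 13, replacing steps 6–8): 9 would be converted (MeI, K2CO3, DMF) into methyl 2-methoxy-6-methylbenzoate F8, which cannot ionize. Lateral lithiation (LiN(iPr)2, THF, −78 °C) and acylation with 4 would give methyl 2-methoxy-6-(2-oxoheptyl)benzoate F9. Noyori ketalization would give methyl 2-methoxy-6-[(2-pentyl-1,3-dioxolan-2-yl)methyl]benzoate F10. Hot KOH in DMSO/H2O would give 2-methoxy-6-[(2-pentyl-1,3-dioxolan-2-yl)methyl]benzoic acid F11. O-alkylation of the carboxyl group with N,N-dimethylformamide di-tert-butyl acetal (toluene, 80 °C, no acid) would give 13.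

Step 5.
- What may go wrong: hydroxide attack at the shielded carbonyl may be too slow, so that prolonged heating degrades the material, or the ketal may hydrolyse during acidification.
- Fallback (sets out from 7, returns at 8, no new compound, F0): the ethyl group would be removed by attack at the alkyl carbon instead of the acyl carbon, with LiSCH2CH2CH3 in a dipolar aprotic solvent at 25–60 °C. Aryl methyl ethers need much higher temperatures. The same cold buffered acidification would follow.

## Further compounds

F1 | step 11 | tert-butyl 4-hydroxy-2-methoxy-6-[(2-pentyl-1,3-dioxolan-2-yl)methyl]benzoate | CCCCCC1(Cc2cc(O)cc(OC)c2C(=O)OC(C)(C)C)OCCO1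
F2 | step 11 | 4-methoxy-2-(methoxymethoxy)-6-[(2-pentyl-1,3-dioxolan-2-yl)methyl]benzoyl fluoride | CCCCCC1(Cc2cc(OC)cc(OCOC)c2C(=O)F)OCCO1
F3 | step 12 | tert-butyl 4-{[2-hydroxy-4-methoxy-6-(2-oxoheptyl)benzoyl]oxy}-2-methoxy-6-(2-oxoheptyl)benzoate | CCCCCC(=O)Cc1cc(OC)cc(O)c1C(=O)Oc1cc(CC(=O)CCCCC)c(C(=O)OC(C)(C)C)c(OC)c1
F4 | step 4 | ethyl 2-(benzyloxy)-4-methoxy-6-methylbenzoate | CCOC(=O)c1c(C)cc(OC)cc1OCc1ccccc1
F5 | step 4 | ethyl 2-(benzyloxy)-4-methoxy-6-(2-oxoheptyl)benzoate | CCCCCC(=O)Cc1cc(OC)cc(OCc2ccccc2)c1C(=O)OCC
F6 | step 4 | ethyl 2-(benzyloxy)-4-methoxy-6-[(2-pentyl-1,3-dioxolan-2-yl)methyl]benzoate | CCCCCC1(Cc2cc(OC)cc(OCc3ccccc3)c2C(=O)OCC)OCCO1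
F7 | step 4 | ethyl 2-hydroxy-4-methoxy-6-[(2-pentyl-1,3-dioxolan-2-yl)methyl]benzoate | CCCCCC1(Cc2cc(OC)cc(O)c2C(=O)OCC)OCCO1
F8 | step 8 | methyl 2-methoxy-6-methylbenzoate | COc1cccc(C)c1C(=O)OC
F9 | step 8 | methyl 2-methoxy-6-(2-oxoheptyl)benzoate | CCCCCC(=O)Cc1cccc(OC)c1C(=O)OC
F10 | step 8 | methyl 2-methoxy-6-[(2-pentyl-1,3-dioxolan-2-yl)methyl]benzoate | CCCCCC1(Cc2cccc(OC)c2C(=O)OC)OCCO1
F11 | step 8 | 2-methoxy-6-[(2-pentyl-1,3-dioxolan-2-yl)methyl]benzoic acid | CCCCCC1(Cc2cccc(OC)c2C(=O)O)OCCO1
F0 | step 5 | none | none
A1 | alternative 1 | benzyl 2-methoxy-6-[(2-pentyl-1,3-dioxolan-2-yl)methyl]-4-{[4-(2-pentyl-1,3-dioxolan-2-yl)but-2-ynoyl]oxy}benzoate | CCCCCC1(CC#CC(=O)Oc2cc(CC3(CCCCC)OCCO3)c(C(=O)OCc3ccccc3)c(OC)c2)OCCO1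
A2 | alternative 1 | [(1,3-dimethoxybuta-1,3-dien-1-yl)oxy]trimethylsilane | C=C(OC)C=C(OC)O[Si](C)(C)C
A3 | alternative 1 | benzyl 4-({2-hydroxy-4-methoxy-6-[(2-pentyl-1,3-dioxolan-2-yl)methyl]benzoyl}oxy)-2-methoxy-6-[(2-pentyl-1,3-dioxolan-2-yl)methyl]benzoate | CCCCCC1(Cc2cc(OC)cc(O)c2C(=O)Oc2cc(CC3(CCCCC)OCCO3)c(C(=O)OCc3ccccc3)c(OC)c2)OCCO1
A4 | alternative 2 | 6-[2,4-dioxo-5-(2-pentyl-1,3-dioxolan-2-yl)pentyl]-2,2-dimethyl-4H-1,3-dioxin-4-one | CCCCCC1(CC(=O)CC(=O)CC2=CC(=O)OC(C)(C)O2)OCCO1
A5 | alternative 2 | benzyl 4-hydroxy-2-methoxy-6-[(2-pentyl-1,3-dioxolan-2-yl)methyl]benzoate | CCCCCC1(Cc2cc(O)cc(OC)c2C(=O)OCc2ccccc2)OCCO1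
A6 | alternative 2 | benzyl 4-({2,4-dihydroxy-6-[(2-pentyl-1,3-dioxolan-2-yl)methyl]benzoyl}oxy)-2-methoxy-6-[(2-pentyl-1,3-dioxolan-2-yl)methyl]benzoate | CCCCCC1(Cc2cc(O)cc(O)c2C(=O)Oc2cc(CC3(CCCCC)OCCO3)c(C(=O)OCc3ccccc3)c(OC)c2)OCCO1
A7 | alternative 3 | 1,5-bis(benzyloxy)-2-iodo-3-[(2-pentyl-1,3-dioxolan-2-yl)methyl]benzene | CCCCCC1(Cc2cc(OCc3ccccc3)cc(OCc3ccccc3)c2I)OCCO1
A8 | alternative 3 | tert-butyl 4-hydroxy-2-methoxy-6-[(2-pentyl-1,3-dioxolan-2-yl)methyl]benzoate | CCCCCC1(Cc2cc(O)cc(OC)c2C(=O)OC(C)(C)C)OCCO1
A9 | alternative 3 | carbon monoxide | [C-]#[O+]
A10 | alternative 3 | tert-butyl 4-({2,4-bis(benzyloxy)-6-[(2-pentyl-1,3-dioxolan-2-yl)methyl]benzoyl}oxy)-2-methoxy-6-[(2-pentyl-1,3-dioxolan-2-yl)methyl]benzoate | CCCCCC1(Cc2cc(OCc3ccccc3)cc(OCc3ccccc3)c2C(=O)Oc2cc(CC3(CCCCC)OCCO3)c(C(=O)OC(C)(C)C)c(OC)c2)OCCO1
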